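**Retrosynthetic overview**

- Feature: ring B (C1'–C6') alternates the oxygen-bearing carbons C2', C4', C6' with the carbon-substituted C1' (CH2 bridge), C3' (prenyl) and C5' (acetyl). C1'–C4' therefore map onto a 2-prenyl-3-oxo ester and C5'–C6' onto an acetyl alkoxy alkyne.
- Key disconnection: C1'–C6' and C4'–C5', by (4+2) cycloaddition of the 1-methoxy-1,3-bis(trimethylsilyloxy) diene 15 with 4-ethoxybut-3-yn-2-one 18, then aromatisation. Ring B is the only ring built; ring A is carried intact from 2,4,6-trihydroxyacetophenone 1.
- Diene 15 comes from keto ester 13, made by γ-benzylation of the dianion of methyl 2-prenylacetoacetate 11 with the MOM-protected ring A benzyl bromide 8 (from 1 by C-methylation, O-methylation, formylation, MOM protection, reduction, bromination).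
- End: acetylation of the 2'- and 4'-hydroxyls, BCl3 cleavage of the O6' ethyl ether and both MOM ethers, methanolysis of the acetates.

Key step: step 12

Remark on locants: ring B is primed (C1' carries the CH2 bridge, C2' OH, C3' prenyl, C4' OH, C5' acetyl, C6' OH); ring A is the ring with the methoxy and C-methyl groups.

Assumption: steps 1 and 2 are taken to give 2 and 3 separable from over-alkylated material by crystallisation or chromatography; bromide 8, diene 15 and ynone 18 are used at once, without storage.

**Route**

Step 1
Reactants: 1 2,4,6-trihydroxyacetophenone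
Product: 2 1-(2,4,6-trihydroxy-3-methylphenyl)ethan-1-one
Conditions: NaOMe (1.1 equiv), MeI (1.0 equiv), MeOH, 0 °C → rt
Reagents that add atoms: iodomethane, CI
Why: Nuclear (C-)methylation of the phloroglucinol phenoxide, which reacts through its β-diketone-like ring carbon; limiting MeI to one equivalent should hold back the 3,5-dimethyl by-product.

Step 2
Reactants: 2 1-(2,4,6-trihydroxy-3-methylphenyl)ethan-1-one
Product: 3 1-(2,6-dihydroxy-4-methoxy-3-methylphenyl)ethan-1-one
Conditions: Me2SO4 (1.05 equiv), K2CO3 (1.1 equiv), acetone, rt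
Reagents that add atoms: dimethyl sulfate, COS(=O)(=O)OC
Why: Williamson etherification; the 4-OH para to the acetyl group is the most acidic and the one least held in a hydrogen bond to the carbonyl, so one equivalent of Me2SO4 should methylate it first.

Step 3
Reactants: 3 1-(2,6-dihydroxy-4-methoxy-3-methylphenyl)ethan-1-one
Product: 5 3-acetyl-2,4-dihydroxy-6-methoxy-5-methylbenzaldehyde, via aryliminium chloride 4 (not isolated)
Conditions: POCl3 (1.2 equiv), DMF (3 equiv), EtOAc, 0 °C → rt; then H2O, 40 °C
Reagents that add atoms: N,N-dimethylformamide, CN(C)C=O; water, O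
Why: Vilsmeier–Haack formylation at the only unsubstituted ring carbon, which is activated by the flanking OH and OMe and by the para OH; acylphloroglucinols are formylated on the ring under these mild conditions.

Step 4
Reactants: 5 3-acetyl-2,4-dihydroxy-6-methoxy-5-methylbenzaldehyde
Product: 6 3-acetyl-6-methoxy-2,4-bis(methoxymethoxy)-5-methylbenzaldehyde
Conditions: MOMCl (4 equiv), iPr2NEt (5 equiv), CH2Cl2, 0 → 40 °C
Reagents that add atoms: chloromethyl methyl ether, COCCl
Why: Williamson-type O-alkylation of both phenols with the highly reactive MOMCl; the carbonyl-flanked hydroxyls are acidic enough for the amine base, and excess reagent with gentle heating should overcome the hydrogen bonding.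

Step 5
Reactants: 6 3-acetyl-6-methoxy-2,4-bis(methoxymethoxy)-5-methylbenzaldehyde
Product: 7 1-[3-(hydroxymethyl)-4-methoxy-2,6-bis(methoxymethoxy)-5-methylphenyl]ethan-1-one
Conditions: NaBH4 (0.5 equiv), MeOH–THF, −20 °C
Reagents that add atoms: none
Why: Hydride reduction of the aldehyde, which is far more electrophilic than the twisted, doubly ortho-substituted aryl methyl ketone, so a limited charge of NaBH4 at low temperature should stop at the benzylic alcohol.

Step 6
Reactants: 7 1-[3-(hydroxymethyl)-4-methoxy-2,6-bis(methoxymethoxy)-5-methylphenyl]ethan-1-one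
Product: 8 1-[3-(bromomethyl)-4-methoxy-2,6-bis(methoxymethoxy)-5-methylphenyl]ethan-1-one
Conditions: CBr4 (1.3 equiv), PPh3 (1.3 equiv), CH2Cl2, 0 °C; short pad of deactivated silica, volatiles removed under high vacuum, used at once
Reagents that add atoms: tetrabromomethane, BrC(Br)(Br)Br
Why: Appel bromination through the alkoxyphosphonium bromide under neutral conditions that spare the MOM acetals; the fully substituted ring leaves no site for ring bromination.

Step 7
Reactants: 9 methyl acetoacetate (1.5 equiv); 10 prenyl bromide (1-bromo-3-methylbut-2-ene)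
Product: 11 methyl 2-acetyl-5-methylhex-4-enoate (methyl 2-prenylacetoacetate)
Conditions: K2CO3 (1.2 equiv), acetone, reflux
Reagents that add atoms: none
Why: Acetoacetic ester C-alkylation of the stabilised enolate with an allylic bromide; the excess of keto ester should suppress dialkylation.

Step 8
Reactants: 11 methyl 2-acetyl-5-methylhex-4-enoate (1.5 equiv); 8 ring A benzyl bromide
Product: 13 methyl 2-{3-[3-acetyl-6-methoxy-2,4-bis(methoxymethoxy)-5-methylphenyl]propanoyl}-5-methylhex-4-enoate, via lithium sodium dienolate 12 (not isolated)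
Conditions: NaH (1.1 equiv per 11), THF, 0 °C; n-BuLi (1.05 equiv per 11), 0 °C; then 8, −78 → 0 °C; aq NH4Cl
Reagents that add atoms: none
Why: γ-Alkylation of a β-keto ester dianion, whose terminal carbanion is its most nucleophilic site and should displace the activated benzylic bromide by SN2 at low temperature faster than it transfers a proton to, or adds to, the hindered aryl ketone.

Step 9
Reactants: 13 keto ester
Product: 14 methyl 5-[3-acetyl-6-methoxy-2,4-bis(methoxymethoxy)-5-methylphenyl]-2-(3-methylbut-2-en-1-yl)-3-(trimethylsilyloxy)pent-2-enoate (E/Z mixture)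
Conditions: TMSCl (1.5 equiv), Et3N (1.6 equiv), toluene, rt, 48 h; filtered under argon
Reagents that add atoms: chlorotrimethylsilane, C[Si](C)(C)Cl
Why: Soft enolisation and O-silylation of the β-keto ester gives the conjugated 3-silyloxy enoate, while triethylamine does not enolise the aryl methyl ketone.

Step 10
Reactants: 14 silyloxy enoate
Product: 15 tris(trimethylsilyl) diene: 1-methoxy-1,3-bis(trimethylsilyloxy)-2-(3-methylbut-2-en-1-yl)penta-1,3-diene carrying at C5 the 6-methoxy-2,4-bis(methoxymethoxy)-5-methyl-3-[1-(trimethylsilyloxy)ethenyl]phenyl group (alkene isomers not separated)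
Conditions: TMSCl (3 equiv), LiN(iPr)2 (2.5 equiv) added last, THF, −78 → 0 °C; pentane, filtration under argon, used crude
Reagents that add atoms: chlorotrimethylsilane, C[Si](C)(C)Cl
Why: Vinylogous (γ) deprotonation of the silyloxy enoate and O-silylation of the dienolate is the standard second stage of 1-alkoxy-1,3-bis(silyloxy) diene synthesis; the ring A acetyl group is enolised and silylated in the same operation, hence the excess of base.

Step 11
Reactants: 16 ethoxyacetylene
Product: 18 4-ethoxybut-3-yn-2-one, via lithium ethoxyacetylide 17 (not isolated)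
Conditions: n-BuLi (1.0 equiv), THF, −78 °C; then cannulated into Ac2O (1.5 equiv), THF, −78 °C; pH 7 buffer, cold extraction, bulb-to-bulb distillation
Reagents that add atoms: acetic anhydride, CC(=O)OC(C)=O
Why: C-acylation of a lithium acetylide by inverse addition to the anhydride; the push-pull ynone formed is a poor carbonyl electrophile, which should disfavour a second addition.

Step 12
Reactants: 15 tris(trimethylsilyl) diene; 18 4-ethoxybut-3-yn-2-one (1.5 equiv)
Product: 20 mallotojaponin with O6' as ethyl ether and the two ring A hydroxyls as MOM ethers, via silylated cyclohexadiene cycloadduct 19 (not isolated)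
Conditions: toluene (0.5 M), 50 °C, argon; then 10% aq citric acid, THF, 0 °C → rt
Reagents that add atoms: none
Why: Proposed new method: the diene terminus C1' (largest HOMO coefficient, vinylogous to both silyloxy groups) should attack the ethoxy-bearing alkyne carbon C6', which is β to the acetyl group and the ketene-like carbon of the ynol ether, so donor and acceptor polarise the alkyne in the same sense; the allenolate then closes on the methoxy(silyloxy)carbenium carbon C4' (6-exo-trig, forming C4'–C5' and completing ring B), or both bonds form in one asynchronous concerted (4+2) event. The closest known reaction type is the Diels–Alder reaction and aromatisation of 1-alkoxy-1,3-bis(silyloxy) dienes and 1,1-dialkoxy-3-silyloxy dienes with alkynones and propiolates to give resorcinols, here extended to a push-pull alkoxy ynone. On acid work-up adduct 19 loses methanol from C4' and its silyl groups, the dienone tautomerises through the C1'–H to the arene, and the ring A silyl enol ether reverts to the acetyl group. No stereocentre survives, so only regio- and chemoselectivity are needed: the regiochemistry follows from the matched polarisation, the alternative (3+3) closure of C3' on the acetyl carbonyl is blocked because C3' carries the prenyl group and could not aromatise, and the aryl silyl enol ether of ring A is far less nucleophilic than the bis(silyloxy) diene. The temperature stays well below that of retro-ene fragmentation of the ethyl ynol ether, and water is excluded until the quench because the ynone hydrates to ethyl acetoacetate.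

Step 13
Reactants: 20 O6'-ethyl bis-MOM mallotojaponin
Product: 21 2',4'-di-O-acetate of 20
Conditions: Ac2O (3 equiv), Et3N (4 equiv), DMAP (0.1 equiv), CH2Cl2, 0 °C → rt
Reagents that add atoms: acetic anhydride, CC(=O)OC(C)=O
Why: DMAP-catalysed acetylation of both ring B phenols; a free 4'-OH would hold the C5' acetyl carbonyl in a boron chelate and leave the O6' ethyl ether unactivated in the next step, and the acetates also keep the phenols from adding to the prenyl alkene.

Step 14
Reactants: 21 diacetate
Product: 22 2',4'-di-O-acetylmallotojaponin (O6' and both ring A hydroxyls free)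
Conditions: BCl3 (1 M in CH2Cl2, 5 equiv), CH2Cl2, −78 → −10 °C; cold H2O
Reagents that add atoms: none
Why: Chelation-assisted ether cleavage: boron bridges the C5' carbonyl and the ethyl ether oxygen and chloride removes the ethyl group, the MOM acetals fall already at −78 °C, and the ring A methyl ether, para to its acetyl group and without a chelating partner, should survive below 0 °C.

Step 15
Reactants: 22 2',4'-di-O-acetylmallotojaponin
Product: 23 mallotojaponin, 1-{3-[(3-acetyl-2,4-dihydroxy-6-methoxy-5-methylphenyl)methyl]-2,4,6-trihydroxy-5-(3-methylbut-2-en-1-yl)phenyl}ethan-1-one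
Conditions: K2CO3 (2 equiv), MeOH, 0 °C, argon; then 1 M HCl to pH 4
Reagents that add atoms: none
Why: Base-mediated transesterification (methanolysis) of the two aryl acetates, which should leave every other group untouched.

**Compound list**

1 | 2,4,6-trihydroxyacetophenone | CC(=O)c1c(O)cc(O)cc1O | starting material
2 | 1-(2,4,6-trihydroxy-3-methylphenyl)ethan-1-one | CC(=O)c1c(O)cc(O)c(C)c1O | intermediate
3 | 1-(2,6-dihydroxy-4-methoxy-3-methylphenyl)ethan-1-one | CC(=O)c1c(O)cc(OC)c(C)c1O | intermediate
4 | N-[(3-acetyl-2,4-dihydroxy-6-methoxy-5-methylphenyl)methylidene]-N-methylmethanaminium chloride | CC(=O)c1c(O)c(C=[N+](C)C)c(OC)c(C)c1O.[Cl-] | intermediate (not isolated)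
5 | 3-acetyl-2,4-dihydroxy-6-methoxy-5-methylbenzaldehyde | CC(=O)c1c(O)c(C=O)c(OC)c(C)c1O | intermediate
6 | 3-acetyl-6-methoxy-2,4-bis(methoxymethoxy)-5-methylbenzaldehyde | CC(=O)c1c(OCOC)c(C=O)c(OC)c(C)c1OCOC | intermediate
7 | 1-[3-(hydroxymethyl)-4-methoxy-2,6-bis(methoxymethoxy)-5-methylphenyl]ethan-1-one | CC(=O)c1c(OCOC)c(CO)c(OC)c(C)c1OCOC | intermediate
8 | 1-[3-(bromomethyl)-4-methoxy-2,6-bis(methoxymethoxy)-5-methylphenyl]ethan-1-one | CC(=O)c1c(OCOC)c(CBr)c(OC)c(C)c1OCOC | intermediate
9 | methyl acetoacetate | COC(=O)CC(C)=O | starting material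
10 | prenyl bromide (1-bromo-3-methylbut-2-ene) | CC(C)=CCBr | starting material
11 | methyl 2-acetyl-5-methylhex-4-enoate | COC(=O)C(CC=C(C)C)C(C)=O | intermediate
12 | lithium sodium dienolate (dianion) of 11 | [Na+].[Li+].COC([O-])=C(CC=C(C)C)C(=C)[O-] | intermediate (not isolated)
13 | methyl 2-{3-[3-acetyl-6-methoxy-2,4-bis(methoxymethoxy)-5-methylphenyl]propanoyl}-5-methylhex-4-enoate | COC(=O)C(CC=C(C)C)C(=O)CCc1c(OC)c(C)c(OCOC)c(C(C)=O)c1OCOC | intermediate
14 | methyl 5-[3-acetyl-6-methoxy-2,4-bis(methoxymethoxy)-5-methylphenyl]-2-(3-methylbut-2-en-1-yl)-3-(trimethylsilyloxy)pent-2-enoate (E/Z mixture) | COC(=O)C(CC=C(C)C)=C(O[Si](C)(C)C)CCc1c(OC)c(C)c(OCOC)c(C(C)=O)c1OCOC | intermediate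
15 | 1-methoxy-1,3-bis(trimethylsilyloxy) diene with C2 prenyl and C4 CH2-(ring A), ring A acetyl as trimethylsilyl enol ether (alkene isomers) | COC(O[Si](C)(C)C)=C(CC=C(C)C)C(O[Si](C)(C)C)=CCc1c(OC)c(C)c(OCOC)c(C(=C)O[Si](C)(C)C)c1OCOC | intermediate
16 | ethoxyacetylene | CCOC#C | starting material
17 | lithium ethoxyacetylide | [Li+].CCOC#[C-] | intermediate (not isolated)
18 | 4-ethoxybut-3-yn-2-one | CC(=O)C#COCC | intermediate
19 | cyclohexa-1,4-diene cycloadduct: C1'H(CH2-ring A), C2'(OTMS)=C3'(prenyl), C4'(OMe)(OTMS), C5'(acetyl)=C6'(OEt); diastereomer mixture | CCOC1=C(C(C)=O)C(OC)(O[Si](C)(C)C)C(CC=C(C)C)=C(O[Si](C)(C)C)C1Cc1c(OC)c(C)c(OCOC)c(C(=C)O[Si](C)(C)C)c1OCOC | intermediate (not isolated)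
20 | mallotojaponin, O6' ethyl ether, ring A hydroxyls as MOM ethers | CCOc1c(C(C)=O)c(O)c(CC=C(C)C)c(O)c1Cc1c(OC)c(C)c(OCOC)c(C(C)=O)c1OCOC | intermediate
21 | 2',4'-di-O-acetate of 20 | CCOc1c(C(C)=O)c(OC(C)=O)c(CC=C(C)C)c(OC(C)=O)c1Cc1c(OC)c(C)c(OCOC)c(C(C)=O)c1OCOC | intermediate
22 | 2',4'-di-O-acetylmallotojaponin | Oc1c(C(C)=O)c(OC(C)=O)c(CC=C(C)C)c(OC(C)=O)c1Cc1c(OC)c(C)c(O)c(C(C)=O)c1O | intermediate
23 | mallotojaponin | COc1c(C)c(O)c(C(C)=O)c(O)c1Cc1c(O)c(CC=C(C)C)c(O)c(C(C)=O)c1O | target

**Step count and risks**

Total steps: 15. Longest linear sequence: 13 (steps 1–6, 8–10, 12–15).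

Step 12 (key step). The push-pull ynone may prove too weak an electrophile for the hindered, doubly substituted diene below the temperature at which the ynol ether fragments. The ynone may also hydrate or oligomerise, the diene may lose silyl groups before it reacts, or the adduct may not aromatise cleanly. The fallback uses known phloroglucinol chemistry and joins the two rings at the bridge instead of building ring B; it sets out from 3 (with 1 and 10) and comes back at 23. Monomer 3 is aminomethylated at its one free ring carbon (CH2O, Me2NH, EtOH; Mannich reaction) to give 1-{3-[(dimethylamino)methyl]-2,6-dihydroxy-4-methoxy-5-methylphenyl}ethan-1-one F1. Separately, 1 is C-prenylated with 10 (aq KOH, 0 °C) to give 1-[2,4,6-trihydroxy-3-(3-methylbut-2-en-1-yl)phenyl]ethan-1-one F2. Heating F1 with F2 in dioxane at 90 °C should expel dimethylamine and generate the ortho-quinone methide of ring A, to which the only free ring carbon of F2 adds, giving 23 directly. F1 has no free ring carbon, so it cannot condense with itself.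

Step 8. The dianion may transfer a proton to, or add to, the ring A acetyl group, and the electron-rich bromide may ionise (self-condensation, or participation of the neighbouring MOM oxygen) before it is displaced. The fallback avoids both the strong base and the benzylic halide; it sets out from aldehyde 6 and comes back at 13. Wittig olefination of 6 with Ph3P=CHC(O)CH2CO2Me as its sodium enolate (NaH, 1 equiv, THF, rt → 50 °C) should give methyl (E)-5-[3-acetyl-6-methoxy-2,4-bis(methoxymethoxy)-5-methylphenyl]-3-oxopent-4-enoate F3. Hydrogenation of the styrene-type double bond (H2, palladium on carbon, EtOAc) gives methyl 5-[3-acetyl-6-methoxy-2,4-bis(methoxymethoxy)-5-methylphenyl]-3-oxopentanoate F4. α-Prenylation of F4 with 10 (K2CO3, acetone) then gives 13.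

Step 14. The chelation-assisted loss of the ethyl group may be slow enough for BCl3 to attack the hindered ring A methyl ether, and the prenyl alkene may be captured by HCl or by the methoxymethyl cation released from the MOM groups. The fallback removes each protecting group with its own mild reagent; it sets out from 20 and comes back at 23. Methanolic HCl at rt removes the two MOM groups to give 6'-O-ethylmallotojaponin F5. Peracetylation (Ac2O, Et3N, DMAP) gives 6'-O-ethylmallotojaponin tetraacetate F6. MgI2·OEt2 in toluene at 60 °C should then cleave only the ethyl ether, through a magnesium chelate with the C5' acetyl group and without free acid, to give mallotojaponin tetraacetate with free 6'-OH F7. Methanolysis (K2CO3, MeOH) gives 23.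

**Further compounds**

F1 | step 12 | 1-{3-[(dimethylamino)methyl]-2,6-dihydroxy-4-methoxy-5-methylphenyl}ethan-1-one | CC(=O)c1c(O)c(CN(C)C)c(OC)c(C)c1O
F2 | step 12 | 1-[2,4,6-trihydroxy-3-(3-methylbut-2-en-1-yl)phenyl]ethan-1-one | CC(=O)c1c(O)cc(O)c(CC=C(C)C)c1O
F3 | step 8 | methyl (E)-5-[3-acetyl-6-methoxy-2,4-bis(methoxymethoxy)-5-methylphenyl]-3-oxopent-4-enoate | COC(=O)CC(=O)/C=C/c1c(OC)c(C)c(OCOC)c(C(C)=O)c1OCOC
F4 | step 8 | methyl 5-[3-acetyl-6-methoxy-2,4-bis(methoxymethoxy)-5-methylphenyl]-3-oxopentanoate | COC(=O)CC(=O)CCc1c(OC)c(C)c(OCOC)c(C(C)=O)c1OCOC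
F5 | step 14 | 6'-O-ethylmallotojaponin | CCOc1c(C(C)=O)c(O)c(CC=C(C)C)c(O)c1Cc1c(OC)c(C)c(O)c(C(C)=O)c1O
F6 | step 14 | 6'-O-ethylmallotojaponin tetraacetate | CCOc1c(C(C)=O)c(OC(C)=O)c(CC=C(C)C)c(OC(C)=O)c1Cc1c(OC)c(C)c(OC(C)=O)c(C(C)=O)c1OC(C)=O
F7 | step 14 | mallotojaponin tetraacetate with free 6'-OH | Oc1c(C(C)=O)c(OC(C)=O)c(CC=C(C)C)c(OC(C)=O)c1Cc1c(OC)c(C)c(OC(C)=O)c(C(C)=O)c1OC(C)=O
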